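Retrosynthesis: the C3–O bond is cut first, which leads back to the (2S)-flavanone. The C4 ketone is traced to a C4 methyl ether, ring C is opened at O1–C2 and C3–C4, and the C8–prenyl bond is cut last (Claisen shift of an aryl ether).
Enabling feature: O1 and C4 are ortho neighbours on the electron-rich ring A, and C2, C3 and ring B together are 2-methoxy-4-vinylphenol. Ring C is therefore the [4+2] adduct of a ring A ortho-quinone methide (C4 at the aldehyde level) and that styrene.
Forward order: rings A and B are bought as arenes and ring A is dressed (7-OMe, 5-OMOM, 8-prenyl). Ring C closes in step 6, C4 is raised to the ketone, C3 is hydroxylated, and both MOM groups are removed.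
Stereochemistry: C2 comes from a chiral phosphate in step 6. C3 is set by C2, because the oxidant arrives anti to the aryl group and the trans isomer is also the more stable one. The C4 epimers disappear at the ketone stage.

Key step: step 6

Assumption: the (R)-configured phosphoric acid is taken to give the (2S)-flavan; if the sense of induction is the opposite, its enantiomer is used with no other change.

Step 1
Reactants: 1 2,4,6-trihydroxybenzaldehyde
Product: 2 2,6-dihydroxy-4-methoxybenzaldehyde
Conditions: Me2SO4 (1.0 equiv), K2CO3 (1.0 equiv), acetone, rt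
Reagents that add atoms: dimethyl sulfate, COS(=O)(=O)OC
Why: Williamson-type O-methylation, in which the 4-OH is the only hydroxyl not hydrogen-bonded to the formyl oxygen and is the most acidic one (a vinylogous acid), so one equivalent each of base and alkylating agent should engage it first.

Step 2
Reactants: 2 2,6-dihydroxy-4-methoxybenzaldehyde
Product: 3 2-hydroxy-4-methoxy-6-(methoxymethoxy)benzaldehyde
Conditions: MOMCl (1.05 equiv), i-Pr2NEt (1.2 equiv), CH2Cl2, 0 °C to rt
Reagents that add atoms: chloromethyl methyl ether, COCCl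
Why: MOM protection of a phenol, in which the two hydroxyls are equivalent and the survivor becomes locked in a strong hydrogen bond to the aldehyde once the first is capped, which is the usual basis for mono-protection of 2,6-dihydroxyaryl carbonyl compounds.

Step 3
Reactants: 3 2-hydroxy-4-methoxy-6-(methoxymethoxy)benzaldehyde; 4 3-chloro-3-methylbut-1-yne
Product: 5 4-methoxy-2-(methoxymethoxy)-6-[(2-methylbut-3-yn-2-yl)oxy]benzaldehyde
Conditions: 4 (1.5 equiv), DBU (1.6 equiv), CuCl2·2H2O (1 mol %), MeCN, 0 °C to rt
Reagents that add atoms: none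
Why: Copper-catalysed propargylic etherification of a phenol by a tertiary propargylic chloride (through a copper allenylidene type electrophile), which runs at or below room temperature and accepts electron-poor phenoxides, so the aryl propargyl ether should not go on to a chromene.

Step 4
Reactants: 5 4-methoxy-2-(methoxymethoxy)-6-[(2-methylbut-3-yn-2-yl)oxy]benzaldehyde
Product: 6 4-methoxy-2-(methoxymethoxy)-6-[(2-methylbut-3-en-2-yl)oxy]benzaldehyde
Conditions: H2 (1 atm), Pd/CaCO3 poisoned with Pb(OAc)2 (Lindlar catalyst), quinoline, EtOAc, rt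
Reagents that add atoms: none
Why: Lindlar semihydrogenation stops a terminal alkyne at the alkene and leaves the aldehyde, the aryl ethers and the MOM acetal untouched.

Step 5
Reactants: 6 4-methoxy-2-(methoxymethoxy)-6-[(2-methylbut-3-en-2-yl)oxy]benzaldehyde
Product: 7 2-hydroxy-4-methoxy-6-(methoxymethoxy)-3-(3-methylbut-2-en-1-yl)benzaldehyde
Conditions: N,N-diethylaniline, 130 °C
Reagents that add atoms: none
Why: Aromatic Claisen rearrangement, whose [3,3] shift inverts the allyl unit so that the 1,1-dimethylallyl ether delivers a linear prenyl group to the only ortho carbon that carries hydrogen, with rearomatisation making the shift irreversible and the gem-dimethyl group lowering the temperature needed.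

Step 6
Reactants: 7 2-hydroxy-4-methoxy-6-(methoxymethoxy)-3-(3-methylbut-2-en-1-yl)benzaldehyde; 8 2-methoxy-4-vinylphenol
Product: 11 (2S)-2-(4-hydroxy-3-methoxyphenyl)-4,7-dimethoxy-5-(methoxymethoxy)-8-(3-methylbut-2-en-1-yl)chroman as both C4 epimers, via dimethyl acetal 9 (not isolated), via methoxy ortho-quinone methide 10 (not isolated)
Conditions: HC(OMe)3 (2 equiv), (R)-3,3'-bis(2,4,6-triisopropylphenyl)-1,1'-binaphthyl-2,2'-diyl hydrogen phosphate (10 mol %), toluene, 0 °C; then 8 (1.3 equiv) added slowly, −20 °C; Et3N quench
Reagents that add atoms: trimethyl orthoformate, COC(OC)OC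
Why: Proposed new method: the phosphoric acid lets 7 exchange with the orthoformate to acetal 9, which loses methanol to the O-protonated form of quinone methide 10, held as a contact ion pair with the chiral phosphate; the CH2 terminus of 8 attacks the cationic methine carbon (C3–C4), the phosphate takes up the 4'-OH proton so that a neutral para-quinone methide results, and the ring A hydroxyl adds to its benzylic carbon (O1–C2). The closest known reaction types are three-component condensations of salicylaldehydes with orthoformates and styrenes under achiral acids, which give 4-alkoxy-2-arylchromans, phosphoric acid-catalysed [4+2] additions of ortho-quinone methides to hydroxystyrenes, and phosphoric acid-catalysed 1,6-additions to para-quinone methides; the new element is an alkoxy-substituted quinone methide cation under enantiocontrol. Ring C closes intermolecularly as an asynchronous inverse-electron-demand hetero-[4+2] cycloaddition, which in its stepwise limit ends in a 6-exo-trig oxa-1,6-addition. C2 is fixed in that O1–C2 closure inside the catalyst pocket, where the phosphate binds the para-quinone methide oxygen and the ring A hydroxyl at the same time, so the steering hydrogen bond is conjugated to the reacting carbon; C4 forms as a mixture, stays labile through re-ionisation so that it cannot cap the selectivity at C2, and is erased in step 9. Regiochemistry follows from matched polarity (nucleophilic CH2 to electrophilic C4, benzylic carbon to oxygen), the MOM group on the second ortho oxygen leaves only the hydroxyl next to the prenyl group free to close, which places prenyl at C8, and the hydrogen-bonded vinylphenol is a far better nucleophile than the prenyl alkene or the ring A carbons. The weak acid, the low temperature and the slow addition of 8 are meant to hold back styrene oligomerisation, prenyl–phenol cyclisation, MOM loss and renewed ionisation of 11.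

Step 7
Reactants: 11 (2S)-2-(4-hydroxy-3-methoxyphenyl)-4,7-dimethoxy-5-(methoxymethoxy)-8-(3-methylbut-2-en-1-yl)chroman
Product: 12 (2S)-4,7-dimethoxy-2-[3-methoxy-4-(methoxymethoxy)phenyl]-5-(methoxymethoxy)-8-(3-methylbut-2-en-1-yl)chroman (C4 epimers)
Conditions: MOMCl (1.3 equiv), i-Pr2NEt (1.6 equiv), CH2Cl2, 0 °C to rt
Reagents that add atoms: chloromethyl methyl ether, COCCl
Why: MOM protection of a phenol under amine base, which keeps the acid-labile C4 methyl ether intact and, by capping the 4'-OH, closes the para-quinone methide channel through which C2 could racemise and shields ring B from the later oxidants.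

Step 8
Reactants: 12 (2S)-4,7-dimethoxy-2-[3-methoxy-4-(methoxymethoxy)phenyl]-5-(methoxymethoxy)-8-(3-methylbut-2-en-1-yl)chroman
Product: 13 (2S)-7-methoxy-2-[3-methoxy-4-(methoxymethoxy)phenyl]-5-(methoxymethoxy)-8-(3-methylbut-2-en-1-yl)chroman-4-ol (C4 epimers)
Conditions: PPTS (10 mol %), THF–H2O (4:1), 0.01 M, rt
Reagents that add atoms: water, O
Why: SN1 solvolysis of a benzylic ether, in which the C4 cation is stabilised by O1, 5-O and 7-O in ortho and para positions as in flavan-4-ol chemistry, so a pyridinium salt and a large excess of water at high dilution should suffice while aryl MOM ethers, the prenyl group and C2 are not touched.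

Step 9
Reactants: 13 (2S)-7-methoxy-2-[3-methoxy-4-(methoxymethoxy)phenyl]-5-(methoxymethoxy)-8-(3-methylbut-2-en-1-yl)chroman-4-ol
Product: 14 (2S)-7-methoxy-2-[3-methoxy-4-(methoxymethoxy)phenyl]-5-(methoxymethoxy)-8-(3-methylbut-2-en-1-yl)chroman-4-one
Conditions: Dess–Martin periodinane (1.2 equiv), NaHCO3, CH2Cl2, 0 °C to rt
Reagents that add atoms: none
Why: Dess–Martin oxidation of a secondary benzylic alcohol under bicarbonate buffer, in which both C4 epimers converge on one ketone, the alkene is inert, and the absence of strong acid or base leaves C2 unchanged.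

Step 10
Reactants: 14 (2S)-7-methoxy-2-[3-methoxy-4-(methoxymethoxy)phenyl]-5-(methoxymethoxy)-8-(3-methylbut-2-en-1-yl)chroman-4-one
Product: 15 (2S)-7-methoxy-2-[3-methoxy-4-(methoxymethoxy)phenyl]-5-(methoxymethoxy)-8-(3-methylbut-2-en-1-yl)-4-(trimethylsilyloxy)-2H-chromene
Conditions: TMSOTf (1.3 equiv), Et3N (3 equiv), CH2Cl2, 0 °C, dark; cold NaHCO3 wash, used crude
Reagents that add atoms: trimethylsilyl trifluoromethanesulfonate, C[Si](C)(C)OS(=O)(=O)C(F)(F)F
Why: Soft enolisation with a silyl triflate and a tertiary amine, in which O-silylation of the ketone precedes loss of a C3 proton, so no free enolate arises and the β-elimination of the O1 phenoxide that would open ring C and racemise C2 is avoided.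

Step 11
Reactants: 15 (2S)-7-methoxy-2-[3-methoxy-4-(methoxymethoxy)phenyl]-5-(methoxymethoxy)-8-(3-methylbut-2-en-1-yl)-4-(trimethylsilyloxy)-2H-chromene
Product: 17 (2R,3R)-3-hydroxy-7-methoxy-2-[3-methoxy-4-(methoxymethoxy)phenyl]-5-(methoxymethoxy)-8-(3-methylbut-2-en-1-yl)chroman-4-one (2,3-trans), via siloxy epoxide 16 (not isolated)
Conditions: dimethyldioxirane (1.0 equiv, acetone solution), CH2Cl2, −78 °C; then aq. citric acid, THF, 0 °C
Reagents that add atoms: dimethyldioxirane, CC1(C)OO1
Why: Rubottom-type oxidation, in which the silyl enol ether conjugated with ring A is far more electron-rich than the prenyl alkene and should take the single equivalent of dioxirane at low temperature, with oxygen delivered to the face opposite the C2 aryl group to set the 2,3-trans relationship, which is also the more stable diequatorial arrangement.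

Step 12
Reactants: 17 (2R,3R)-3-hydroxy-7-methoxy-2-[3-methoxy-4-(methoxymethoxy)phenyl]-5-(methoxymethoxy)-8-(3-methylbut-2-en-1-yl)chroman-4-one
Product: 18 (2R,3R)-3,5-dihydroxy-2-(4-hydroxy-3-methoxyphenyl)-7-methoxy-8-(3-methylbut-2-en-1-yl)chroman-4-one (CNP0195184.1)
Conditions: HCl (1.25 M in MeOH), 40 °C
Reagents that add atoms: none
Why: Acid-catalysed acetal exchange removes both aryl MOM groups (the 5-O-MOM helped by the peri carbonyl), the prenyl group is flanked only by O1 and 7-OMe so that no chroman can form, and the trans-dihydroflavonol should hold its configuration in mild acid.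

Compound list
1 | 2,4,6-trihydroxybenzaldehyde | O=Cc1c(O)cc(O)cc1O | starting material
2 | 2,6-dihydroxy-4-methoxybenzaldehyde | COc1cc(O)c(C=O)c(O)c1 | intermediate
3 | 2-hydroxy-4-methoxy-6-(methoxymethoxy)benzaldehyde | COCOc1cc(OC)cc(O)c1C=O | intermediate
4 | 3-chloro-3-methylbut-1-yne | C#CC(C)(C)Cl | starting material
5 | 4-methoxy-2-(methoxymethoxy)-6-[(2-methylbut-3-yn-2-yl)oxy]benzaldehyde | COCOc1cc(OC)cc(OC(C)(C)C#C)c1C=O | intermediate
6 | 4-methoxy-2-(methoxymethoxy)-6-[(2-methylbut-3-en-2-yl)oxy]benzaldehyde | COCOc1cc(OC)cc(OC(C)(C)C=C)c1C=O | intermediate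
7 | 2-hydroxy-4-methoxy-6-(methoxymethoxy)-3-(3-methylbut-2-en-1-yl)benzaldehyde | COCOc1cc(OC)c(CC=C(C)C)c(O)c1C=O | intermediate
8 | 2-methoxy-4-vinylphenol | C=Cc1ccc(O)c(OC)c1 | starting material
9 | dimethyl acetal of 7, 2-(dimethoxymethyl)-5-methoxy-3-(methoxymethoxy)-6-(3-methylbut-2-en-1-yl)phenol | COCOc1cc(OC)c(CC=C(C)C)c(O)c1C(OC)OC | intermediate
10 | 3-methoxy-6-(methoxymethylidene)-5-(methoxymethoxy)-2-(3-methylbut-2-en-1-yl)cyclohexa-2,4-dien-1-one (reacts as its O-protonated ion pair with the phosphate; exocyclic alkene geometry undefined) | COC=C1C(=O)C(CC=C(C)C)=C(OC)C=C1OCOC | intermediate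
11 | (2S)-2-(4-hydroxy-3-methoxyphenyl)-4,7-dimethoxy-5-(methoxymethoxy)-8-(3-methylbut-2-en-1-yl)chroman, both C4 epimers | COc1cc([C@H]2Oc3c(CC=C(C)C)c(OC)cc(OCOC)c3C(OC)C2)ccc1O | intermediate
12 | (2S)-4,7-dimethoxy-2-[3-methoxy-4-(methoxymethoxy)phenyl]-5-(methoxymethoxy)-8-(3-methylbut-2-en-1-yl)chroman, both C4 epimers | COc1cc([C@H]2Oc3c(CC=C(C)C)c(OC)cc(OCOC)c3C(OC)C2)ccc1OCOC | intermediate
13 | (2S)-7-methoxy-2-[3-methoxy-4-(methoxymethoxy)phenyl]-5-(methoxymethoxy)-8-(3-methylbut-2-en-1-yl)chroman-4-ol, both C4 epimers | COc1cc([C@H]2Oc3c(CC=C(C)C)c(OC)cc(OCOC)c3C(O)C2)ccc1OCOC | intermediate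
14 | (2S)-7-methoxy-2-[3-methoxy-4-(methoxymethoxy)phenyl]-5-(methoxymethoxy)-8-(3-methylbut-2-en-1-yl)chroman-4-one | COc1cc([C@H]2Oc3c(CC=C(C)C)c(OC)cc(OCOC)c3C(=O)C2)ccc1OCOC | intermediate
15 | (2S)-7-methoxy-2-[3-methoxy-4-(methoxymethoxy)phenyl]-5-(methoxymethoxy)-8-(3-methylbut-2-en-1-yl)-4-(trimethylsilyloxy)-2H-chromene | COc1cc([C@H]2Oc3c(CC=C(C)C)c(OC)cc(OCOC)c3C(O[Si](C)(C)C)=C2)ccc1OCOC | intermediate
16 | 3,4-epoxide of 15, C2 arranged as in 15, epoxide oxygen on the ring C face opposite the C2 aryl group, trimethylsilyloxy group retained at C4 | COc1cc([C@H]2Oc3c(CC=C(C)C)c(OC)cc(OCOC)c3[C@]4(O[Si](C)(C)C)O[C@H]24)ccc1OCOC | intermediate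
17 | (2R,3R)-3-hydroxy-7-methoxy-2-[3-methoxy-4-(methoxymethoxy)phenyl]-5-(methoxymethoxy)-8-(3-methylbut-2-en-1-yl)chroman-4-one | COc1cc([C@H]2Oc3c(CC=C(C)C)c(OC)cc(OCOC)c3C(=O)[C@@H]2O)ccc1OCOC | intermediate
18 | (2R,3R)-3,5-dihydroxy-2-(4-hydroxy-3-methoxyphenyl)-7-methoxy-8-(3-methylbut-2-en-1-yl)chroman-4-one | COc1cc([C@H]2Oc3c(CC=C(C)C)c(OC)cc(O)c3C(=O)[C@@H]2O)ccc1O | target

Total step count: 12. Longest linear sequence: 12 steps (1 to 18); 4 and 8 enter as purchased.

Steps most likely to fail

1. Step 6.
- What may go wrong: facial selectivity in the O1–C2 closure may be poor. The cation may also be lost to oligomerisation of the vinylphenol, to arylation by ring A carbons, or to renewed ionisation at C4 of the adduct followed by a second addition.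
- Fallback: it sets out from 7 and 8, returns at 14, keeps the ring C disconnection, and moves the origin of chirality to a resolution.
- The known achiral version of the condensation (HC(OMe)3, catalytic p-TsOH·H2O, CH2Cl2, 0 °C) should give the racemic 4-methoxyflavan F1.
- The operations of steps 7 to 9 then lead through the racemic 4'-O-MOM ether F2 and the racemic flavan-4-ol F3 to the racemic flavanone F4.
- Kinetic resolution of F4 follows by asymmetric transfer hydrogenation (RuCl(p-cymene)[(R,R)-TsDPEN], HCO2H–Et3N, EtOAc, rt, stopped near half conversion). By the usual sense of induction for aryl ketones, this should reduce the (2R)-ketone faster to the cis-(2R,4R)-flavan-4-ol F5 and leave 14, which is separated by chromatography.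
- The same resolution can raise the purity of 14 if step 6 gives only partial enrichment.

2. Step 11.
- What may go wrong: the dioxirane may also epoxidise the prenyl double bond, or the enol silane may hydrolyse back to the ketone before oxygen transfer.
- Fallback: it sets out from 14, returns at 17, and replaces the electrophilic oxidation of a neutral enol ether by a Davis hydroxylation of an enolate.
- NaN(SiMe3)2 in THF at −78 °C gives the sodium enolate F8. This is trapped at once with 2-(phenylsulfonyl)-3-phenyloxaziridine and quenched with acetic acid at −78 °C.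
- The oxaziridine does not attack unactivated alkenes at this temperature and should again approach anti to the aryl group. The short lifetime of the cold enolate is meant to limit opening of ring C.

3. Step 3.
- What may go wrong: O-alkylation of the hydrogen-bonded, electron-poor phenoxide by the tertiary propargylic chloride may be sluggish, so that elimination of the chloride to the enyne takes over.
- Fallback: it sets out from 3, returns at 7, and builds the prenyl group from an allyl group.
- Allyl bromide with K2CO3 in DMF gives the allyl ether F6.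
- Aromatic Claisen rearrangement (N,N-diethylaniline, 190 °C) gives the 3-allylphenol F7.
- Cross metathesis with 2-methylbut-2-ene (second-generation Grubbs catalyst (H2IMes)(PCy3)Cl2Ru=CHPh, CH2Cl2, 40 °C) converts the allyl into the prenyl group.

Further compounds
F1 | step 6 | racemic 2-(4-hydroxy-3-methoxyphenyl)-4,7-dimethoxy-5-(methoxymethoxy)-8-(3-methylbut-2-en-1-yl)chroman | COc1cc(C2Oc3c(CC=C(C)C)c(OC)cc(OCOC)c3C(OC)C2)ccc1O
F2 | step 6 | racemic 4,7-dimethoxy-2-[3-methoxy-4-(methoxymethoxy)phenyl]-5-(methoxymethoxy)-8-(3-methylbut-2-en-1-yl)chroman | COc1cc(C2Oc3c(CC=C(C)C)c(OC)cc(OCOC)c3C(OC)C2)ccc1OCOC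
F3 | step 6 | racemic 7-methoxy-2-[3-methoxy-4-(methoxymethoxy)phenyl]-5-(methoxymethoxy)-8-(3-methylbut-2-en-1-yl)chroman-4-ol | COc1cc(C2Oc3c(CC=C(C)C)c(OC)cc(OCOC)c3C(O)C2)ccc1OCOC
F4 | step 6 | racemic 7-methoxy-2-[3-methoxy-4-(methoxymethoxy)phenyl]-5-(methoxymethoxy)-8-(3-methylbut-2-en-1-yl)chroman-4-one | COc1cc(C2Oc3c(CC=C(C)C)c(OC)cc(OCOC)c3C(=O)C2)ccc1OCOC
F5 | step 6 | (2R,4R)-7-methoxy-2-[3-methoxy-4-(methoxymethoxy)phenyl]-5-(methoxymethoxy)-8-(3-methylbut-2-en-1-yl)chroman-4-ol (2,4-cis) | COc1cc([C@@H]2Oc3c(CC=C(C)C)c(OC)cc(OCOC)c3[C@H](O)C2)ccc1OCOC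
F6 | step 3 | 2-(allyloxy)-4-methoxy-6-(methoxymethoxy)benzaldehyde | C=CCOc1cc(OC)cc(OCOC)c1C=O
F7 | step 3 | 3-allyl-2-hydroxy-4-methoxy-6-(methoxymethoxy)benzaldehyde | C=CCc1c(O)c(C=O)c(OCOC)cc1OC
F8 | step 11 | sodium enolate of 14 | COc1cc([C@H]2Oc3c(CC=C(C)C)c(OC)cc(OCOC)c3C([O-])=C2)ccc1OCOC.[Na+]
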